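If partner, and not an equilibrium, is what stops the product in this flask, the choice of remedy hangs on one number. We reckon on that supposition, which one run cannot prove.

| flask | starting material | partner | free catalyst | remark | time |
|---|---|---|---|---|---|
| delta | 1 M | 1.5 M | 1 mM | the very flask that is asked about, followed so far |  |
| flask | 1.0 M | 1.50 M | 1.0 mM |  | 8.0 d |

delta run (percent of the starting material charged)

| time / d | product / % | starting material / % |
|---|---|---|
| 0.333 | 2.1 | 97.8 |
| 0.833 | 5.3 | 95.5 |
| 1.67 | 8.2 | 91.3 |
| 2.50 | 9.4 | 89.6 |
| 4.00 | 10.2 | 89.0 |
| 5.00 | 10.6 | 89.9 |

(scatter of a reading: 0.5 percentage points)

- dawn: at 8.0 d take out 90% of the product then present, then wait 15 d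
- summer: at 8.0 d add free catalyst, 100% of the amount charged, then wait 15 d
- winter: at 8.0 d add partner, 50.0% of the amount charged, then wait 15 d
- spring: change nothing and wait 15 d more

- removed product is counted in
- additions bring no volume worth counting

1. product, in percent of the starting material first charged, at 8.0 d
2. the remedy with the largest gain of product, or "none" below 2 percentage points (dawn / summer / winter / spring / none)
3. product present, with what was taken out counted in, in percent of the starting material first charged, after winter
4. product present, with what was taken out counted in, in percent of the starting material first charged, after spring

The readings flatten at 10.6% by 5.00 d, and starting material and product together still make 101%. We suppose that one partner enters each product, by a path first order in partner, while the rest of the partner is lost to itself, by a path second order in it. Dividing one rate by the other removes time: at partner concentration B, the share a/(a + B) of the partner used becomes product. Summed down from the charge, the product made is a times the logarithm of one plus charge over a. The last reading then gives 0.106 M of product, and putting each value of a back into that sum until it stands still gives a = 0.0260 M, the crossover concentration, the partner concentration at which both paths take partner equally fast.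

Partner would then be the limiting reagent, so we expect nothing from dawn, summer or spring, and we choose winter. Its addition starts lower than the first charge, so its share is at least the first charge's average, which puts the product after winter no lower than 15.9%. Being the smaller portion, it makes no more than the first charge did, which gives at most 21.2%. The crossover tightens this to a gain of 8.8 percentage points, hence 19.4%.

The forecast gives 10.9% now, 11% after spring and 15.3% after winter, below our bracket, and picks dawn, saying “I favour equilibrium”.

The flask gives 10.4% now and 10.4% after spring, and the best remedy is winter, with 20.0%, inside the bracket . Dawn gains 0 points and summer 0 points.

    partner + free catalyst → catalyst intermediate A (k = 65.0 M⁻¹ h⁻¹)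
    2 partner → homo dimer (k = 0.260 M⁻¹ h⁻¹)
    catalyst intermediate A ⇌ catalyst intermediate B (K = 1.30, k = 33.0 h⁻¹)
    catalyst intermediate D → free catalyst + product (k = 69.0 h⁻¹)
    starting material + catalyst intermediate B ⇌ catalyst intermediate C (K = 0.110 M⁻¹, k = 2500 M⁻¹ h⁻¹)
    catalyst intermediate C → by-product + catalyst intermediate D (k = 74.0 h⁻¹)

In this flask partner stands at 0% at 8.00 d, beside 0.698 M of homo dimer, and winter's gain of 9.6 points stands against the 8.8 points from our crossover. For the neighbour flask with 4.0 × 10⁻⁴ M of free catalyst, taking the crossover in proportion to catalyst gives 5.19%, and that flask gave 6.05%. The asked flask has come to rest: partner stands at 0.0481% of its charge by 4.00 d, and its slowest mode at 8.00 d has a half-life of 0.444 d. Left ten times as long, to 80.0 d, it changes nothing: product still reads 10.4%.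

The earlier runs and the new flask were generated by integration from invented constants; the scatter is artificial.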